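A direct plan would close the furan ring onto a finished arene: iodolactone A1 (side chain masked as a dihydrocoumarin) would be annulated with alkyne A2 under palladium catalysis to furochromenone A3, and MeMgBr, then mild acid, would unveil side chain, phenols and aldehyde. Its weakest steps would be the iodination of the dimethoxychromanone (two free ring positions of similar electron density would compete), the heteroannulation (a methyl ether, not a phenol, would have to supply the ring oxygen with loss of chloromethane, a closure without firm precedent and with unsecured alkyne regiochemistry) and the final Grignard step (one reagent would have to open a lactone twice and cleave two hindered pivalates while sparing an acetal).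

**Strategy.** The route buys the furan and builds the benzenoid ring of the benzofuran (C3a, C4, C5, C6, C7, C7a) onto it. That ring carries OH at C4, the alkyl chain at C5, OMe at C6 and H at C7: exactly the pattern that an arylketene and a 1-methoxyalkyne write in a benzannulation. Irradiation of furyl diazo ketone 12 with ynol ether 17 triggers Wolff rearrangement, [2+2] cycloaddition, four-electron ring opening and six-electron electrocyclisation onto furan C3, forming C4–C5, C6–C7 and C3a–C4 in one operation. No arene is halogenated, no ether oxygen has to close a ring, and the side chain arrives complete, so no lactone mask or Grignard end game is needed.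

Key step: step 8

Remark: the target is achiral, so no stereocentre has to be set; 4-bromo-2-methylbutan-2-ol (13) is assumed to be commercially available.

Step 1
Reactants: 1 4-bromobenzene-1,3-diol
Product: 2 1-bromo-2,4-bis(triisopropylsilyloxy)benzene
Conditions: i-Pr3SiCl (2.4 equiv), imidazole (5 equiv), DMF, rt to 40 °C
Reagents that add atoms: chlorotriisopropylsilane (CC(C)[Si](Cl)(C(C)C)C(C)C)
Why: Imidazole-promoted O-silylation of both phenols; the bulky silyl ethers should survive the organolithium and palladium steps, are poor directors of ortho-lithiation, and fall to fluoride at the end.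

Step 2
Reactants: 3 furan-3-carbaldehyde
Product: 4 2-(furan-3-yl)-1,3-dioxolane
Conditions: HOCH2CH2OH (1.5 equiv), p-TsOH·H2O (1 mol %), benzene, reflux (Dean–Stark)
Reagents that add atoms: ethylene glycol (OCCO)
Why: Acid-catalysed acetalisation with azeotropic removal of water; the dioxolane masks the future formyl group against organolithiums and later directs the lithiation to C2.

Step 3
Reactants: 4 2-(furan-3-yl)-1,3-dioxolane; 2 1-bromo-2,4-bis(triisopropylsilyloxy)benzene
Product: 7 2-{2-[2,4-bis(triisopropylsilyloxy)phenyl]furan-3-yl}-1,3-dioxolane, via 2-lithiofuran acetal 5 (not isolated), via furylzinc chloride 6 (not isolated)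
Conditions: n-BuLi (1.0 equiv), THF, −78 °C; ZnCl2 (1.1 equiv), −78 °C to rt; then 2 (0.9 equiv), Pd2(dba)3 (1.5 mol %), XPhos (6 mol %), THF, 60 °C
Reagents that add atoms: none
Why: Directed α-lithiation of the 3-substituted furan at C2 (flanked by the ring oxygen and the coordinating acetal), transmetalation to zinc and Negishi coupling with the hindered, electron-rich aryl bromide under a bulky biarylphosphine–palladium catalyst; keeping the metal on the furan avoids an ortho-lithiated aryl silyl ether, which could suffer retro-Brook silyl migration.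

Step 4
Reactants: 7 2-{2-[2,4-bis(triisopropylsilyloxy)phenyl]furan-3-yl}-1,3-dioxolane
Product: 9 1-{5-[2,4-bis(triisopropylsilyloxy)phenyl]-4-(1,3-dioxolan-2-yl)furan-2-yl}ethan-1-one, via 5-lithiofuran 8 (not isolated)
Conditions: n-BuLi (1.1 equiv), THF, −78 to −30 °C; MeC(O)N(OMe)Me (1.3 equiv), −78 to 0 °C; sat. aq. NH4Cl
Reagents that add atoms: N-methoxy-N-methylacetamide (CC(=O)N(C)OC)
Why: α-Lithiation of the furan at C5, its only remaining α-hydrogen, and acylation with a Weinreb amide, whose chelated tetrahedral adduct prevents over-addition; the hindered silyloxy groups should not direct lithiation into the aryl ring.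

Step 5
Reactants: 9 1-{5-[2,4-bis(triisopropylsilyloxy)phenyl]-4-(1,3-dioxolan-2-yl)furan-2-yl}ethan-1-one
Product: 12 1-{5-[2,4-bis(triisopropylsilyloxy)phenyl]-4-(1,3-dioxolan-2-yl)furan-2-yl}-2-diazoethan-1-one, via lithium enolate 10 (not isolated), via trifluoroacetyl diketone 11 (not isolated)
Conditions: LiN(SiMe3)2 (1.1 equiv), THF, −78 °C; CF3CO2CH2CF3 (1.2 equiv); sat. aq. NH4Cl; then MsN3 (1.5 equiv), Et3N (1.5 equiv), H2O (1 equiv), MeCN, rt
Reagents that add atoms: methanesulfonyl azide (CS(=O)(=O)N=[N+]=[N-])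
Why: Detrifluoroacetylative diazo transfer: Claisen-type trifluoroacetylation of the ketone enolate activates the methyl group, and mesyl azide then transfers the diazo group with loss of the trifluoroacetyl unit as its sulfonamide, under basic conditions that leave acetal and silyl ethers alone.

Step 6
Reactants: 13 4-bromo-2-methylbutan-2-ol
Product: 14 [(4-bromo-2-methylbutan-2-yl)oxy]triethylsilane
Conditions: Et3SiOTf (1.2 equiv), 2,6-lutidine (1.5 equiv), CH2Cl2, 0 °C
Reagents that add atoms: triethylsilyl trifluoromethanesulfonate (CC[Si](CC)(CC)OS(=O)(=O)C(F)(F)F)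
Why: Silyl triflate/2,6-lutidine silylation, the standard method for tertiary alcohols; the ether keeps the alcohol from adding to the ketene in step 8.

Step 7
Reactants: 15 2-chloro-1,1-dimethoxyethane; 14 [(4-bromo-2-methylbutan-2-yl)oxy]triethylsilane
Product: 17 1-methoxy-5-methyl-5-(triethylsilyloxy)hex-1-yne, via sodium methoxyethynide 16 (not isolated)
Conditions: NaNH2 (3.0 equiv), liq. NH3, −33 °C; then 14 (0.8 equiv), THF, −33 °C to rt
Reagents that add atoms: none
Why: Twofold amide-induced elimination (methanol, then HCl) and deprotonation give the sodium alkoxyacetylide, which the primary bromide alkylates by SN2 (the classical preparation of 1-alkoxy-1-alkynes from chloroacetaldehyde acetals).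

Step 8
Reactants: 12 1-{5-[2,4-bis(triisopropylsilyloxy)phenyl]-4-(1,3-dioxolan-2-yl)furan-2-yl}-2-diazoethan-1-one; 17 1-methoxy-5-methyl-5-(triethylsilyloxy)hex-1-yne
Product: 22 2-[2,4-bis(triisopropylsilyloxy)phenyl]-3-(1,3-dioxolan-2-yl)-6-methoxy-5-[3-methyl-3-(triethylsilyloxy)butyl]-1-benzofuran-4-ol, via furylketene 18 (not isolated), via furylcyclobutenone 19 (not isolated), via dienylketene 20 (not isolated), via 3aH-benzofuranone 21 (not isolated)
Conditions: hν (254 nm, low-pressure Hg lamps, Vycor), 17 (1.5 equiv), ClCH2CH2Cl, rt; then 80 °C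
Reagents that add atoms: none
Why: Benzannulation of a heteroaryl α-diazo ketone with an ynol ether (the Danheiser benzannulation in its diazo ketone variant is the closest known reaction type): light expels N2 from 12 and the furyl group migrates (Wolff rearrangement) to ketene 18, whose electrophilic carbonyl carbon bonds to the nucleophilic, alkyl-bearing carbon of 17 in a [2+2] cycloaddition that gives 3-methoxycyclobutenone 19. Reversible four-electron electrocyclic opening of 19 (light, completed by heat) gives dienylketene 20, and a thermal disrotatory six-electron electrocyclisation of the ketene C=C, the enol ether C=C and the furan C2=C3 bond closes the six-membered ring by forming C3a–C4, after which tautomerisation of 3aH-benzofuranone 21 restores the furan and gives phenol 22. No stereocentre remains, since C4 of 19 and C3a of 21 are transient. The step needs regiocontrol only: the polarisation of the ynol ether places the chain ortho (C5) and OMe meta (C6) to the new hydroxyl (C4), and the ketene-bearing furan carbon has the ring oxygen as one neighbour and C3–H as the other, so closure can occur at one position only and must give the 4-hydroxybenzofuran. The low aromatic stabilisation of furan eases the dearomatising closure, and a methoxyalkyne, unlike an ethoxyalkyne, cannot lose an alkene by retro-ene fragmentation at 80 °C. The tertiary alcohol is silylated and the aldehyde masked so that neither can trap the ketene.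

Step 9
Reactants: 22 2-[2,4-bis(triisopropylsilyloxy)phenyl]-3-(1,3-dioxolan-2-yl)-6-methoxy-5-[3-methyl-3-(triethylsilyloxy)butyl]-1-benzofuran-4-ol
Product: 24 2-(2,4-dihydroxyphenyl)-4-hydroxy-5-(3-hydroxy-3-methylbutyl)-6-methoxy-1-benzofuran-3-carbaldehyde (Ebenfuran V), via tetrahydroxy acetal 23 (not isolated)
Conditions: Bu4NF (3.5 equiv), THF, 0 °C to rt; then 1 M aq. HCl (to pH 2), rt
Reagents that add atoms: water (O)
Why: Fluoride cleaves the two aryl silyl ethers and the tertiary triethylsilyl ether, and dilute aqueous acid then hydrolyses the dioxolane on the electron-rich benzofuran (acetal hydrolysis through a stabilised oxocarbenium ion) under conditions too mild for the tertiary alcohol to ionise or cyclise onto the 4-hydroxyl.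

**Compound list**
1 | 4-bromobenzene-1,3-diol (4-bromoresorcinol) | Oc1ccc(Br)c(O)c1 | starting material
2 | 1-bromo-2,4-bis(triisopropylsilyloxy)benzene | Brc1ccc(O[Si](C(C)C)(C(C)C)C(C)C)cc1O[Si](C(C)C)(C(C)C)C(C)C | intermediate
3 | furan-3-carbaldehyde | O=Cc1ccoc1 | starting material
4 | 2-(furan-3-yl)-1,3-dioxolane | c1cc(C2OCCO2)co1 | intermediate
5 | [3-(1,3-dioxolan-2-yl)furan-2-yl]lithium | [Li]c1occc1C1OCCO1 | intermediate
6 | chloro[3-(1,3-dioxolan-2-yl)furan-2-yl]zinc | Cl[Zn]c1occc1C1OCCO1 | intermediate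
7 | 2-{2-[2,4-bis(triisopropylsilyloxy)phenyl]furan-3-yl}-1,3-dioxolane | c1coc(-c2ccc(O[Si](C(C)C)(C(C)C)C(C)C)cc2O[Si](C(C)C)(C(C)C)C(C)C)c1C1OCCO1 | intermediate
8 | {5-[2,4-bis(triisopropylsilyloxy)phenyl]-4-(1,3-dioxolan-2-yl)furan-2-yl}lithium | [Li]c1cc(C2OCCO2)c(-c2ccc(O[Si](C(C)C)(C(C)C)C(C)C)cc2O[Si](C(C)C)(C(C)C)C(C)C)o1 | intermediate
9 | 1-{5-[2,4-bis(triisopropylsilyloxy)phenyl]-4-(1,3-dioxolan-2-yl)furan-2-yl}ethan-1-one | CC(=O)c1cc(C2OCCO2)c(-c2ccc(O[Si](C(C)C)(C(C)C)C(C)C)cc2O[Si](C(C)C)(C(C)C)C(C)C)o1 | intermediate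
10 | lithium enolate of 9 (lithium 1-arylfuranyl-ethen-1-olate) | [Li]OC(=C)c1cc(C2OCCO2)c(-c2ccc(O[Si](C(C)C)(C(C)C)C(C)C)cc2O[Si](C(C)C)(C(C)C)C(C)C)o1 | intermediate
11 | 1-{5-[2,4-bis(triisopropylsilyloxy)phenyl]-4-(1,3-dioxolan-2-yl)furan-2-yl}-4,4,4-trifluorobutane-1,3-dione | O=C(CC(=O)C(F)(F)F)c1cc(C2OCCO2)c(-c2ccc(O[Si](C(C)C)(C(C)C)C(C)C)cc2O[Si](C(C)C)(C(C)C)C(C)C)o1 | intermediate
12 | 1-{5-[2,4-bis(triisopropylsilyloxy)phenyl]-4-(1,3-dioxolan-2-yl)furan-2-yl}-2-diazoethan-1-one | [N-]=[N+]=CC(=O)c1cc(C2OCCO2)c(-c2ccc(O[Si](C(C)C)(C(C)C)C(C)C)cc2O[Si](C(C)C)(C(C)C)C(C)C)o1 | intermediate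
13 | 4-bromo-2-methylbutan-2-ol | CC(C)(O)CCBr | starting material
14 | [(4-bromo-2-methylbutan-2-yl)oxy]triethylsilane | CC[Si](CC)(CC)OC(C)(C)CCBr | intermediate
15 | 2-chloro-1,1-dimethoxyethane (chloroacetaldehyde dimethyl acetal) | COC(CCl)OC | starting material
16 | sodium methoxyethynide | COC#C[Na] | intermediate
17 | 1-methoxy-5-methyl-5-(triethylsilyloxy)hex-1-yne | COC#CCCC(C)(C)O[Si](CC)(CC)CC | intermediate
18 | 2-{5-[2,4-bis(triisopropylsilyloxy)phenyl]-4-(1,3-dioxolan-2-yl)furan-2-yl}ethen-1-one (furylketene) | O=C=Cc1cc(C2OCCO2)c(-c2ccc(O[Si](C(C)C)(C(C)C)C(C)C)cc2O[Si](C(C)C)(C(C)C)C(C)C)o1 | intermediate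
19 | 4-{5-[2,4-bis(triisopropylsilyloxy)phenyl]-4-(1,3-dioxolan-2-yl)furan-2-yl}-3-methoxy-2-[3-methyl-3-(triethylsilyloxy)butyl]cyclobut-2-en-1-one (racemic) | O=C1C(CCC(C)(C)O[Si](CC)(CC)CC)=C(OC)C1c1cc(C2OCCO2)c(-c2ccc(O[Si](C(C)C)(C(C)C)C(C)C)cc2O[Si](C(C)C)(C(C)C)C(C)C)o1 | intermediate
20 | (3E)-4-{5-[2,4-bis(triisopropylsilyloxy)phenyl]-4-(1,3-dioxolan-2-yl)furan-2-yl}-3-methoxy-2-[3-methyl-3-(triethylsilyloxy)butyl]buta-1,3-dien-1-one (ketene carbon cis to the furyl group) | O=C=C(CCC(C)(C)O[Si](CC)(CC)CC)/C(OC)=C\c1cc(C2OCCO2)c(-c2ccc(O[Si](C(C)C)(C(C)C)C(C)C)cc2O[Si](C(C)C)(C(C)C)C(C)C)o1 | intermediate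
21 | 2-[2,4-bis(triisopropylsilyloxy)phenyl]-3-(1,3-dioxolan-2-yl)-6-methoxy-5-[3-methyl-3-(triethylsilyloxy)butyl]-1-benzofuran-4(3aH)-one (racemic) | O=C1C(CCC(C)(C)O[Si](CC)(CC)CC)=C(OC)C=C2OC(-c3ccc(O[Si](C(C)C)(C(C)C)C(C)C)cc3O[Si](C(C)C)(C(C)C)C(C)C)=C(C3OCCO3)C12 | intermediate
22 | 2-[2,4-bis(triisopropylsilyloxy)phenyl]-3-(1,3-dioxolan-2-yl)-6-methoxy-5-[3-methyl-3-(triethylsilyloxy)butyl]-1-benzofuran-4-ol | COc1cc2oc(-c3ccc(O[Si](C(C)C)(C(C)C)C(C)C)cc3O[Si](C(C)C)(C(C)C)C(C)C)c(C3OCCO3)c2c(O)c1CCC(C)(C)O[Si](CC)(CC)CC | intermediate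
23 | 4-[3-(1,3-dioxolan-2-yl)-4-hydroxy-5-(3-hydroxy-3-methylbutyl)-6-methoxy-1-benzofuran-2-yl]benzene-1,3-diol | COc1cc2oc(-c3ccc(O)cc3O)c(C3OCCO3)c2c(O)c1CCC(C)(C)O | intermediate
24 | 2-(2,4-dihydroxyphenyl)-4-hydroxy-5-(3-hydroxy-3-methylbutyl)-6-methoxy-1-benzofuran-3-carbaldehyde (Ebenfuran V, achiral) | COc1cc2oc(-c3ccc(O)cc3O)c(C=O)c2c(O)c1CCC(C)(C)O | target

**Count.** Total: 9 steps. Longest linear sequence: 6 steps (steps 2, 3, 4, 5, 8, 9, from furan-3-carbaldehyde).

**Steps most likely to fail**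

Step 8. The arylfuran chromophore may take up most of the 254 nm light so that the Wolff rearrangement stalls, or ketene 18 may dimerise or acylate the product phenol before it meets the alkyne. The fallback sets out from 12 and comes back to the route at ketene 18 (and so at 22); it makes the ketene without light. Silver-catalysed Wolff rearrangement of 12 in wet THF (AgO2CPh, Et3N, H2O) would give {5-[2,4-bis(triisopropylsilyloxy)phenyl]-4-(1,3-dioxolan-2-yl)furan-2-yl}acetic acid F1. 1-Chloro-N,N,2-trimethylprop-1-en-1-amine would convert it under neutral conditions into the corresponding acetyl chloride F2. Slow addition of Et3N to F2 and 17 in toluene at 80 °C would release 18 by dehydrochlorination in the presence of the alkyne, and cycloaddition, ring opening and electrocyclisation would then run thermally to 22.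

Step 3. Lithiation may occur in part at C5 instead of C2, or oxidative addition of the hindered, electron-rich aryl bromide may be so slow that the furylzinc reagent decomposes or homocouples. The fallback sets out from 2 and comes back at 7; the substitution pattern is fixed by a purchased halide. Miyaura borylation of 2 (B2pin2, PdCl2(dppf), KOAc, dioxane, 90 °C) would give 2-[2,4-bis(triisopropylsilyloxy)phenyl]-4,4,5,5-tetramethyl-1,3,2-dioxaborolane F3. Suzuki coupling with commercial 2-bromofuran-3-carbaldehyde F4 (Pd(PPh3)4, K3PO4, toluene/H2O, 80 °C) would give 2-[2,4-bis(triisopropylsilyloxy)phenyl]furan-3-carbaldehyde F5. Acetalisation with 1,2-bis(trimethylsilyloxy)ethane and catalytic Me3SiOTf (CH2Cl2, −78 °C) would give 7.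

Step 7. The basic acetylide may eliminate HBr from 14 instead of displacing bromide, or the acid-sensitive ynol ether may hydrate to the ester during isolation. The fallback sets out from 14 and comes back at 17; the triple bond is made by elimination, not by alkylation. Magnesium insertion into 14 (Mg, THF) would give bromo[3-methyl-3-(triethylsilyloxy)butyl]magnesium F6, which would add once to commercial N,2-dimethoxy-N-methylacetamide F7 to give 1-methoxy-5-methyl-5-(triethylsilyloxy)hexan-2-one F8. Chelation-controlled enolisation toward the methoxy-bearing carbon and O-triflation (LiN(SiMe3)2, PhNTf2, THF, −78 °C) would give (1Z)-1-methoxy-5-methyl-5-(triethylsilyloxy)hex-1-en-2-yl trifluoromethanesulfonate F9. Anti elimination of triflic acid with KOt-Bu (THF, −78 °C) would give 17.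

**Further compounds**
F1 | step 8 | {5-[2,4-bis(triisopropylsilyloxy)phenyl]-4-(1,3-dioxolan-2-yl)furan-2-yl}acetic acid | OC(=O)Cc1cc(C2OCCO2)c(-c2ccc(O[Si](C(C)C)(C(C)C)C(C)C)cc2O[Si](C(C)C)(C(C)C)C(C)C)o1
F2 | step 8 | {5-[2,4-bis(triisopropylsilyloxy)phenyl]-4-(1,3-dioxolan-2-yl)furan-2-yl}acetyl chloride | ClC(=O)Cc1cc(C2OCCO2)c(-c2ccc(O[Si](C(C)C)(C(C)C)C(C)C)cc2O[Si](C(C)C)(C(C)C)C(C)C)o1
F3 | step 3 | 2-[2,4-bis(triisopropylsilyloxy)phenyl]-4,4,5,5-tetramethyl-1,3,2-dioxaborolane | CC1(C)OB(OC1(C)C)c1ccc(O[Si](C(C)C)(C(C)C)C(C)C)cc1O[Si](C(C)C)(C(C)C)C(C)C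
F4 | step 3 | 2-bromofuran-3-carbaldehyde | O=Cc1ccoc1Br
F5 | step 3 | 2-[2,4-bis(triisopropylsilyloxy)phenyl]furan-3-carbaldehyde | O=Cc1ccoc1-c1ccc(O[Si](C(C)C)(C(C)C)C(C)C)cc1O[Si](C(C)C)(C(C)C)C(C)C
F6 | step 7 | bromo[3-methyl-3-(triethylsilyloxy)butyl]magnesium | Br[Mg]CCC(C)(C)O[Si](CC)(CC)CC
F7 | step 7 | N,2-dimethoxy-N-methylacetamide | COCC(=O)N(C)OC
F8 | step 7 | 1-methoxy-5-methyl-5-(triethylsilyloxy)hexan-2-one | COCC(=O)CCC(C)(C)O[Si](CC)(CC)CC
F9 | step 7 | (1Z)-1-methoxy-5-methyl-5-(triethylsilyloxy)hex-1-en-2-yl trifluoromethanesulfonate | CO/C=C(\OS(=O)(=O)C(F)(F)F)CCC(C)(C)O[Si](CC)(CC)CC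
A1 | direct plan | 8-iodo-5,7-dimethoxy-3,4-dihydro-2H-chromen-2-one | O=C1CCc2c(OC)cc(OC)c(I)c2O1
A2 | direct plan | 4-(3,3-diethoxyprop-1-yn-1-yl)-1,3-phenylene bis(2,2-dimethylpropanoate) | CCOC(OCC)C#Cc1ccc(OC(=O)C(C)(C)C)cc1OC(=O)C(C)(C)C
A3 | direct plan | 4-[9-(diethoxymethyl)-5-methoxy-2-oxo-3,4-dihydro-2H-furo[2,3-h]chromen-8-yl]-1,3-phenylene bis(2,2-dimethylpropanoate) | COc1cc2oc(-c3ccc(OC(=O)C(C)(C)C)cc3OC(=O)C(C)(C)C)c(C(OCC)OCC)c2c2OC(=O)CCc12
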